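**Conventions.** Locants C1–C15 are the germacrane locants of the target: ring C1–C10, C11–C13 the acrylate unit on C7, C14 on C10, C15 on C4. "cis" for a ring alkene means that its two ring bonds are cis. Compound numbers are those of the steps below.

**Assumption.** The (S) phosphoric acid in step 9 is taken to send the allyl unit to the Si face of the aldehyde, as the accepted hydrogen-bonding model for phosphoric acid-catalysed crotylborations predicts; if the sense proves opposite, the (R) catalyst is used and nothing else changes.

## Analysis of the target

Target 31 is a germacranolide: a ten-membered carbocycle (C1–C10) with two trisubstituted ring alkenes, C1=C10 and C4=C5, each cis in the ring and each bearing a hydroxymethyl group (C14 on C10, C15 on C4). A five-membered α-methylene lactone (O–C6–C7–C11–C12, exocyclic C11=C13) is fused trans across C6–C7, and C8 carries an angelate ester. The three contiguous stereocentres are C6 (R, oxygen α), C7 (R, hydrogen α) and C8 (R, oxygen β), so the C8 oxygen is cis and the C6 oxygen trans to the C7–C11 bond. The sensitive groups are the methylene lactone (a Michael acceptor), the (Z)-configured angelate (which isomerises to the tiglate under nucleophilic or basic catalysis), the two primary allylic alcohols, and the 1,5-diene in a medium ring (prone to acid-induced transannular cyclisation). The difficulties are the closure of a ten-membered ring with two alkenes of defined geometry, the stereotriad, and the need to hold C12 at the acid level while C14 and C15 end at the alcohol level. The strategy rests on C6: without the lactone it is a methylene between the C4=C5 alkene and C7, γ to the C12 carboxyl. Oxidation of that one C–H bond gives a γ-hydroxy acid that closes the lactone ring by itself, so C6–O, O–C12, the lactone ring and the C6 stereocentre can be added last to a carbocycle whose only stereocentres are C7 and C8.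

## Retrosynthetic reasoning

**Angelate.** The C8–O acyl bond of 31 is cut first, which leads to angelic acid 28 and the triol lactone 26. Putting this isomerisable (Z)-enoate on last keeps it away from every basic, reducing and enzymatic step. The forward sequence only has to tell the secondary C8 hydroxyl from the two primary allylic ones, which the bis-silyl ether 27 and its ester 30 do.

**Lactone (key disconnection).** In 26 the C6–O and O–C12 bonds are cut together. This removes the lactone ring and the C6 stereocentre and leaves the carboxylate 24, the salt of acid 23, with a plain methylene at C6. The cut is placed here because C6–H is the bond that germacranolide biosynthesis oxidises, and no small reagent can pick it out from the allylic C–H bonds at C2, C3 and C9. Forward, an enzyme must hydroxylate the 6α C–H of 24 and the resulting hydroxy carboxylate 25 must lactonise onto C12.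

**Oxidation levels.** Carboxylate 24 is traced to lactol 22 by an aldehyde-selective oxidation, and 22 to the macrocyclic lactone diester 21 by one hydride reduction. In 21 the C8 oxygen and C12 are tied up as a cis-fused 12,8-lactone. A C12 ester could not be kept intact while the C14 and C15 esters are reduced, whereas a lactone stops at the lactol, from which the acid level is regained without touching the alcohols. The same ring protects the C8 hydroxyl and holds the two side chains on one face for the ring closure.

**Ten-membered ring.** Macrocycle 21 is opened at C4=C5 to aldehyde 20, made from alcohol 19. This alkene is an enoate whose ester (C15) is trans to C6, which is the normal outcome of an olefination with an α-substituted phosphonoacetate, so ring closure and alkene geometry are solved by one reaction. The forward step must close a medium ring under conditions mild enough for the methylene lactone.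

**C7–C8 bond.** Alcohol 19 is cut between C7 and C8 into aldehyde 11 and allylboronate 16. One intermolecular allylboration through a closed transition state forms the bond, both stereocentres and the C11=C13 methylene, and the borate 17 lactonises to 18. The syn relationship needed follows from the alkene geometry of 16, and the absolute sense from a chiral phosphoric acid. The C14 carboxyl in 11 is a tert-butyl ester so that the C8 oxygen, which is γ to both C12 and C14, lactonises only onto the methyl ester at C12.

**Allylboronate.** Boronate 16 comes from acetate 15 by allylic borylation with transposition, 15 from adduct 14, and 14 from methyl acrylate 12 and aldehyde 13. The stereocentre of 14 is lost on the way, so it is made as the racemate.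

**Aldehyde fragment.** Aldehyde 11 comes from the terminal alkene 9 by oxidative cleavage through diol 10. Diene 9 is cut at C1=C10 into aldehyde 4 and ylide 8; the stabilised ylide gives the enoate with C2 cis to C9 and does not disturb the phosphonoacetate. Ylide 8 is made from 5 and 6 through salt 7, and 4 from acetal 3, the alkylation product of 1 with 2.

## Alternatives that were turned down

**Alternative 1:** The ring would be closed at C2–C3. Pd(PPh3)4 (zerovalent palladium) ionises an allylic carbonate next to C4 to a 2-carbomethoxyallyl complex, and a sulfonyl-stabilised carbanion at C2 attacks C3, which gives the ten-membered enoate A1 with C6 (as an ether), C7 and C8 already in place. In its favour, both C5 epimers of the open-chain precursor converge on one allyl complex, soft-carbanion allylations are among the more dependable medium-ring closures, and the C6 oxygen is set by ordinary chemistry. Against it, A1 is far from 31: the sulfone must be removed reductively from a skipped diene-enoate, the C15 ester reduced, and C12 (a protected allylic alcohol in A1) oxidised to the acid level next to an equally allylic C6 hydroxyl. Four different protecting groups must come off in order, and attack at C3 versus C5 and the enoate geometry are open points. On the reliability of the ring-forming step this alternative is stronger than an enzymatic C–H oxidation. The chosen route offers in exchange that C6 never needs protection or its own stereocontrol, and that the lactone appears in final form in one operation with far fewer steps after ring closure.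

**Alternative 2:** The cut is at C7–C8. SmI2 (divalent samarium) reduces a C8 aldehyde to a ketyl that adds to C7 of a butenolide already holding the C6 stereocentre, which gives A2 with ring, lactone, C7 and C8 formed at once. In its favour, the lactone and C6 come from known chemistry and A2 is only a few steps from 31. Against it, the ketyl must reach the butenolide through a ten-membered transition state, where simple reduction of the aldehyde and pinacol coupling compete. The C7 and C8 configurations rest on induction from C6 through a flexible ring-forming geometry, the aldehyde is β,γ-unsaturated, and A2 lacks C13, so the lactone must be methylenated next to a free C8 hydroxyl. It is as short as the chosen route in the endgame and stronger in needing no enzyme. The chosen route instead sets C7 and C8 in an intermolecular addition with a well-understood closed transition state under catalyst control and carries the methylene from the start.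

**Alternative 3:** A six-membered ring is expanded. KH with 18-crown-6 turns a 1,2-dialkenyl cyclohexenol from the perillyl chiral pool into its alkoxide, whose [3,3] shift forms C8–C9, breaks the six-ring bond and gives the cyclodecadienone A3. This is the strongest of the four on ring construction, because a ring expansion avoids the entropic cost of medium-ring closure, and the chirality is cheap. Against it, A3 holds only the C8 stereocentre: C7 has neither its configuration nor the C11–C13 unit, and C6 is a ketone. Enolate alkylation at C7 relative to C8, β-face reduction of a conjugated ketone, lactonisation and methylenation would follow, that is three stereochemical operations on a flexible ring. A shift that normally gives a trans alkene from a chair geometry would also have to give both ring alkenes cis. The chosen route concentrates its risk in one step, but after that step C6, C7, C8 and the lactone are complete.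

Key step: step 14

## Steps

Step 1
Reactants: 1 triethyl phosphonoacetate; 2 2-(2-bromoethyl)-1,3-dioxolane
Product: 3 ethyl 2-(diethoxyphosphoryl)-4-(1,3-dioxolan-2-yl)butanoate (racemic)
Conditions: NaH, DMF, 0 °C → 60 °C
Reagents that add atoms: none
Why: SN2 alkylation of the sodium phosphonoacetate by the primary bromide forms C3–C4; the stabilised anion is too weakly basic to eliminate the bromide, and a second alkylation is slow for steric reasons.

Step 2
Reactants: 3 ethyl 2-(diethoxyphosphoryl)-4-(1,3-dioxolan-2-yl)butanoate
Product: 4 ethyl 2-(diethoxyphosphoryl)-5-oxopentanoate (racemic)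
Conditions: 1 M HCl, THF, rt
Reagents that add atoms: water, O
Why: Acid-catalysed acetal hydrolysis frees the C1 aldehyde; the phosphonate and the ethyl ester are stable to dilute aqueous acid at room temperature.

Step 3
Reactants: 5 tert-butyl (triphenylphosphoranylidene)acetate; 6 allyl bromide
Product: 8 tert-butyl 2-(triphenylphosphoranylidene)pent-4-enoate, via phosphonium bromide 7 (not isolated)
Conditions: CH2Cl2, reflux; then 1 M NaOH (aq.), rt
Reagents that add atoms: none
Why: C-alkylation of the ester-stabilised ylide by the allylic bromide gives salt 7, which aqueous base deprotonates to the α-allyl ylide; the allyl group supplies C9 and C8.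

Step 4
Reactants: 4 ethyl 2-(diethoxyphosphoryl)-5-oxopentanoate; 8 tert-butyl 2-(triphenylphosphoranylidene)pent-4-enoate
Product: 9 1-tert-butyl 7-ethyl (2E)-6-(diethoxyphosphoryl)-2-(prop-2-en-1-yl)hept-2-enedioate
Conditions: toluene, 90 °C
Reagents that add atoms: none
Why: Wittig reaction of an α-substituted ester-stabilised ylide with an unhindered aliphatic aldehyde, which should give the (E)-enoate (C2 trans to the ester and so cis to C9). The neutral ylide is far too weak a base to deprotonate the phosphonoacetate of 4.

Step 5
Reactants: 9 1-tert-butyl 7-ethyl (2E)-6-(diethoxyphosphoryl)-2-(prop-2-en-1-yl)hept-2-enedioate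
Product: 11 1-tert-butyl 7-ethyl (2E)-6-(diethoxyphosphoryl)-2-(2-oxoethyl)hept-2-enedioate, via vicinal diol 10 (not isolated)
Conditions: K2OsO4·2H2O (2 mol %), NaIO4, 2,6-lutidine, 1,4-dioxane/H2O (3:1), rt
Reagents that add atoms: sodium periodate, [Na+].[O-]I(=O)(=O)=O
Why: Lemieux–Johnson cleavage: osmium-catalysed dihydroxylation takes the electron-rich monosubstituted alkene in preference to the trisubstituted, ester-conjugated C1=C10 alkene, and periodate cleaves diol 10 to the C8 aldehyde. The β,γ-unsaturated aldehyde is used at once, without chromatography on basic media.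

Step 6
Reactants: 12 methyl acrylate; 13 3-[(tert-butyldimethylsilyl)oxy]propanal
Product: 14 methyl 5-[(tert-butyldimethylsilyl)oxy]-3-hydroxy-2-methylidenepentanoate (racemic)
Conditions: DABCO (1 equiv), 1,4-dioxane/H2O (1:1), rt
Reagents that add atoms: none
Why: Morita–Baylis–Hillman reaction of an unhindered aliphatic aldehyde with an acrylate under amine catalysis joins C7 to C11; the carbinol stereocentre is removed in step 8, so the racemate is used.

Step 7
Reactants: 14 methyl 5-[(tert-butyldimethylsilyl)oxy]-3-hydroxy-2-methylidenepentanoate
Product: 15 methyl 3-acetoxy-5-[(tert-butyldimethylsilyl)oxy]-2-methylidenepentanoate (racemic)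
Conditions: Ac2O, pyridine, DMAP (cat.), CH2Cl2, 0 °C
Reagents that add atoms: acetic anhydride, CC(=O)OC(C)=O
Why: Acetylation turns the secondary allylic hydroxyl into the leaving group for the allylic substitution of step 8.

Step 8
Reactants: 15 methyl 3-acetoxy-5-[(tert-butyldimethylsilyl)oxy]-2-methylidenepentanoate
Product: 16 methyl (2E)-5-[(tert-butyldimethylsilyl)oxy]-2-[(4,4,5,5-tetramethyl-1,3,2-dioxaborolan-2-yl)methyl]pent-2-enoate
Conditions: B2pin2, CuCl, LiCl, KOAc, DMF, rt
Reagents that add atoms: bis(pinacolato)diboron, CC1(C)OB(OC1(C)C)B1OC(C)(C)C(C)(C)O1
Why: Copper-mediated SN2′ borylation of a Morita–Baylis–Hillman acetate: the boryl-copper species adds to the terminal methylene (C13) and acetate leaves from C7. The trisubstituted alkene should form with C6 trans to the ester and cis to CH2B, the geometry that leads to the syn adduct.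

Step 9
Reactants: 11 1-tert-butyl 7-ethyl (2E)-6-(diethoxyphosphoryl)-2-(2-oxoethyl)hept-2-enedioate; 16 methyl (2E)-5-[(tert-butyldimethylsilyl)oxy]-2-[(4,4,5,5-tetramethyl-1,3,2-dioxaborolan-2-yl)methyl]pent-2-enoate
Product: 19 (7R,8R)-cis-12,8-lactone primary alcohol, via pinacol borate adduct 17 (not isolated), via silyl ether lactone 18 (not isolated)
Conditions: (S)-3,3′-bis(2,4,6-triisopropylphenyl)-1,1′-binaphthyl-2,2′-diyl hydrogen phosphate (5 mol %), 4 Å molecular sieves, toluene, rt; then camphorsulfonic acid (cat.), MeOH, rt
Reagents that add atoms: none
Why: Chiral phosphoric acid-catalysed allylboration through a closed six-membered chair transition state: the acid activates the boronate and holds the formyl hydrogen so that C7 adds to the Si face of C8, and the geometry of 16 (C6 cis to CH2B) becomes the syn relationship of the C8 oxygen and the C7 side chain, which sets C7 (R) and C8 (R) together. The uncatalysed addition of such ester-bearing allylboronates is very slow at room temperature, so the catalysed path should dominate. Acid in methanol then closes the five-membered lactone from borate 17 onto the methyl ester (the tert-butyl enoate at C14 is inert to acyl substitution) and cleaves the primary silyl ether of 18.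

Step 10
Reactants: 19 (7R,8R)-cis-12,8-lactone primary alcohol
Product: 20 (7R,8R)-cis-12,8-lactone C5 aldehyde
Conditions: Dess–Martin periodinane, NaHCO3, CH2Cl2, 0 °C → rt
Reagents that add atoms: none
Why: Dess–Martin oxidation of the primary alcohol under buffered, non-basic conditions leaves the methylene lactone, the phosphonoacetate and the C7 stereocentre untouched.

Step 11
Reactants: 20 (7R,8R)-cis-12,8-lactone C5 aldehyde
Product: 21 14-tert-butyl 15-ethyl (7R,8R)-cis,cis-germacra-1(10),4,11(13)-trien-12,8β-olide-14,15-dioate
Conditions: LiCl, iPr2NEt, MeCN, 1 mM (slow addition of 20), 40 °C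
Reagents that add atoms: none
Why: Intramolecular Horner–Wadsworth–Emmons reaction under Masamune–Roush conditions at high dilution closes the ten-membered ring at C4=C5; the cis-fused lactone and the cis C1=C10 alkene hold the aldehyde and the phosphonate on the same side. The E preference of α-substituted phosphonoacetates and the lower strain of a cis ring alkene both favour the enoate with C3 and C6 cis, and the amine base is too weak to enolise the aldehyde.

Step 12
Reactants: 21 14-tert-butyl 15-ethyl (7R,8R)-cis,cis-germacra-1(10),4,11(13)-trien-12,8β-olide-14,15-dioate
Product: 22 (7R,8R)-14,15-dihydroxy-cis,cis-germacra-1(10),4,11(13)-trien-12,8β-lactol (mixture of C12 epimers)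
Conditions: iBu2AlH (8 equiv), CH2Cl2, −78 → −30 °C; aq. potassium sodium tartrate
Reagents that add atoms: none
Why: Hydride reduction in which the two conjugated esters go to the allylic alcohols by 1,2-reduction, while the lactone stops at the lactol because its tetrahedral aluminium hemiacetal is stable at low temperature. No ring stereocentre is touched.

Step 13
Reactants: 22 (7R,8R)-14,15-dihydroxy-cis,cis-germacra-1(10),4,11(13)-trien-12,8β-lactol
Product: 24 lithium (7R,8R)-8β,14,15-trihydroxy-cis,cis-germacra-1(10),4,11(13)-trien-12-oate, via free trihydroxy acid 23 (not isolated)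
Conditions: NaClO2, NaH2PO4, 2-methyl-2-butene, tBuOH/H2O, 0 °C → rt; then LiOH (aq.) to pH 10–11; reverse-phase desalting, lyophilisation
Reagents that add atoms: sodium chlorite, [Na+].[O-]Cl=O; lithium hydroxide, [Li+].[OH-]
Why: Pinnick oxidation acts on the hydroxy-aldehyde form of the lactol and gives the acrylic acid 23 without touching the primary allylic alcohols or the alkenes, since the alkene additive scavenges hypochlorite. Lithium hydroxide then converts the acid, and any material that has closed back onto C8, into the carboxylate, which cannot lactonise.

Step 14
Reactants: 24 lithium (7R,8R)-8β,14,15-trihydroxy-cis,cis-germacra-1(10),4,11(13)-trien-12-oate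
Product: 26 (6R,7R,8R)-8β,14,15-trihydroxy-cis,cis-germacra-1(10),4,11(13)-trien-12,6α-olide, via lithium 6α-hydroxy carboxylate 25 (not isolated)
Conditions: CYP71-family germacrene A acid 6α-hydroxylase (eupatolide-synthase type, variant chosen by screening) and its NADPH–cytochrome P450 reductase in yeast microsomes, NADPH (cat.), glucose 6-phosphate, glucose-6-phosphate dehydrogenase, air, potassium phosphate buffer pH 7.5, 30 °C; then citric acid to pH 5, EtOAc
Reagents that add atoms: dioxygen, O=O
Why: Proposed new method: the heme iron-oxo species of the enzyme (formally tetravalent iron with a porphyrin radical cation) should abstract the 6α hydrogen of 24, which is allylic to C4=C5 and γ to the carboxylate that anchors the substrate, and oxygen rebound on the same face should give the 6α-hydroxy carboxylate 25. The closest known reaction type is the P450-catalysed 6α-hydroxylation and lactonisation of germacrene A acid and of its 8β-hydroxy derivative in the biosynthesis of costunolide and eupatolide; 24 differs from those substrates in its cis ring alkenes and its two hydroxymethyl groups, and no enzyme has been shown to accept it. The lactone ring closes by 5-exo-trig attack of the C6 hydroxyl on the trigonal C12 carboxyl carbon with loss of water, during the incubation or on the mild acidification of the work-up. The new C6 stereocentre (R, oxygen α) is set by the active site, which presents only the α face of C6 to the iron-oxo unit, and C7 and C8 are not touched. The step needs site selectivity for C6–H over the allylic C–H bonds at C2, C3 and C9 and the carbinol C–H bonds at C14 and C15, and chemoselectivity against alkene epoxidation; carboxylate binding and the fit of the ring in the pocket must secure this, so a panel of wild-type and mutated enzymes is screened. Holding 24 as its salt at pH 7.5 keeps the C8 hydroxyl from lactonising before the oxidation, and once C6 is hydroxylated the trans-fused 12,6-lactone is the ring that the natural 8β-hydroxy substrates also close.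

Step 15
Reactants: 26 (6R,7R,8R)-8β,14,15-trihydroxy-cis,cis-germacra-1(10),4,11(13)-trien-12,6α-olide
Product: 27 14,15-bis-O-(tert-butyldimethylsilyl) ether of 26
Conditions: TBSCl (2.2 equiv), imidazole, DMF, 0 °C
Reagents that add atoms: tert-butyldimethylsilyl chloride, CC(C)(C)[Si](C)(C)Cl
Why: Silylation of the two unhindered primary allylic alcohols should be much faster than that of the secondary C8 hydroxyl, which sits next to the ring fusion.

Step 16
Reactants: 27 14,15-bis-O-(tert-butyldimethylsilyl) ether of 26; 28 angelic acid
Product: 30 14,15-bis-O-(tert-butyldimethylsilyl) ether of the target, via mixed anhydride 29 (not isolated)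
Conditions: 28, 2,4,6-trichlorobenzoyl chloride, Et3N, toluene, rt; then 27, toluene, 80 °C
Reagents that add atoms: none
Why: Yamaguchi esterification: the mixed anhydride 29 acylates the C8 alcohol at the less hindered angeloyl carbonyl. Running it without a nucleophilic pyridine catalyst avoids the conjugate addition–elimination that isomerises angelates (Z) to tiglates (E).

Step 17
Reactants: 30 14,15-bis-O-(tert-butyldimethylsilyl) ether of the target
Product: 31 (6R,7R,8R)-8β-angeloyloxy-14,15-dihydroxy-cis,cis-germacra-1(10),4,11(13)-trien-12,6α-olide (CNP0182172.4)
Conditions: HF·pyridine, pyridine, THF, 0 °C → rt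
Reagents that add atoms: none
Why: Buffered fluoride cleaves the two primary silyl ethers; the medium is neither basic enough to isomerise the angelate or open the lactone nor acidic enough to start transannular cyclisation of the 1,5-diene.

## Compound list

1 | triethyl phosphonoacetate | CCOC(=O)CP(=O)(OCC)OCC | starting material
2 | 2-(2-bromoethyl)-1,3-dioxolane | BrCCC1OCCO1 | starting material
3 | ethyl 2-(diethoxyphosphoryl)-4-(1,3-dioxolan-2-yl)butanoate (racemic) | CCOC(=O)C(CCC1OCCO1)P(=O)(OCC)OCC | intermediate
4 | ethyl 2-(diethoxyphosphoryl)-5-oxopentanoate (racemic) | CCOC(=O)C(CCC=O)P(=O)(OCC)OCC | intermediate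
5 | tert-butyl (triphenylphosphoranylidene)acetate | CC(C)(C)OC(=O)C=P(c1ccccc1)(c1ccccc1)c1ccccc1 | starting material
6 | allyl bromide (3-bromoprop-1-ene) | C=CCBr | starting material
7 | [1-(tert-butoxy)-1-oxopent-4-en-2-yl]triphenylphosphonium bromide | CC(C)(C)OC(=O)C(CC=C)[P+](c1ccccc1)(c1ccccc1)c1ccccc1.[Br-] | intermediate (not isolated)
8 | tert-butyl 2-(triphenylphosphoranylidene)pent-4-enoate | CC(C)(C)OC(=O)C(CC=C)=P(c1ccccc1)(c1ccccc1)c1ccccc1 | intermediate
9 | 1-tert-butyl 7-ethyl (2E)-6-(diethoxyphosphoryl)-2-(prop-2-en-1-yl)hept-2-enedioate | CC(C)(C)OC(=O)/C(CC=C)=C/CCC(C(=O)OCC)P(=O)(OCC)OCC | intermediate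
10 | 1-tert-butyl 7-ethyl (2E)-6-(diethoxyphosphoryl)-2-(2,3-dihydroxypropyl)hept-2-enedioate | CC(C)(C)OC(=O)/C(CC(O)CO)=C/CCC(C(=O)OCC)P(=O)(OCC)OCC | intermediate (not isolated)
11 | 1-tert-butyl 7-ethyl (2E)-6-(diethoxyphosphoryl)-2-(2-oxoethyl)hept-2-enedioate | CC(C)(C)OC(=O)/C(CC=O)=C/CCC(C(=O)OCC)P(=O)(OCC)OCC | intermediate
12 | methyl acrylate | C=CC(=O)OC | starting material
13 | 3-[(tert-butyldimethylsilyl)oxy]propanal | O=CCCO[Si](C)(C)C(C)(C)C | starting material
14 | methyl 5-[(tert-butyldimethylsilyl)oxy]-3-hydroxy-2-methylidenepentanoate (racemic) | C=C(C(=O)OC)C(O)CCO[Si](C)(C)C(C)(C)C | intermediate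
15 | methyl 3-acetoxy-5-[(tert-butyldimethylsilyl)oxy]-2-methylidenepentanoate (racemic) | C=C(C(=O)OC)C(OC(C)=O)CCO[Si](C)(C)C(C)(C)C | intermediate
16 | methyl (2E)-5-[(tert-butyldimethylsilyl)oxy]-2-[(4,4,5,5-tetramethyl-1,3,2-dioxaborolan-2-yl)methyl]pent-2-enoate | COC(=O)/C(CB1OC(C)(C)C(C)(C)O1)=C/CCO[Si](C)(C)C(C)(C)C | intermediate
17 | (7R,8R) syn allylboration adduct as its C8 pinacol borate: open chain with C12 methyl ester, C11=C13 methylene, C5 silyl ether, C14 tert-butyl ester (C2 cis to C9) and the C4 phosphonoacetate | C=C(C(=O)OC)[C@@H](CCO[Si](C)(C)C(C)(C)C)[C@H](OB1OC(C)(C)C(C)(C)O1)C/C(C(=O)OC(C)(C)C)=C\CCC(C(=O)OCC)P(=O)(OCC)OCC | intermediate (not isolated)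
18 | (7R,8R)-cis-12,8-lactone (α-methylene-γ-butyrolactone) with C5 silyl ether; C8 bears the chain C9–C10(CO2tBu)=C1–C2–C3–C4H(CO2Et)P(O)(OEt)2 | C=C1C(=O)O[C@H](C/C(C(=O)OC(C)(C)C)=C\CCC(C(=O)OCC)P(=O)(OCC)OCC)[C@@H]1CCO[Si](C)(C)C(C)(C)C | intermediate (not isolated)
19 | (7R,8R)-cis-12,8-lactone primary alcohol (C5–OH) | C=C1C(=O)O[C@H](C/C(C(=O)OC(C)(C)C)=C\CCC(C(=O)OCC)P(=O)(OCC)OCC)[C@@H]1CCO | intermediate
20 | (7R,8R)-cis-12,8-lactone C5 aldehyde | C=C1C(=O)O[C@H](C/C(C(=O)OC(C)(C)C)=C\CCC(C(=O)OCC)P(=O)(OCC)OCC)[C@@H]1CC=O | intermediate
21 | 14-tert-butyl 15-ethyl (7R,8R)-cis,cis-germacra-1(10),4,11(13)-trien-12,8β-olide-14,15-dioate | C=C1C(=O)O[C@@H]2C/C(C(=O)OC(C)(C)C)=C\CC/C(C(=O)OCC)=C\C[C@H]12 | intermediate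
22 | (7R,8R)-14,15-dihydroxy-cis,cis-germacra-1(10),4,11(13)-trien-12,8β-lactol (C12 epimers) | C=C1C(O)O[C@@H]2C/C(CO)=C\CC/C(CO)=C\C[C@H]12 | intermediate
23 | (7R,8R)-8β,14,15-trihydroxy-cis,cis-germacra-1(10),4,11(13)-trien-12-oic acid | C=C(C(=O)O)[C@H]1C/C=C(/CO)CC/C=C(/CO)C[C@H]1O | intermediate (not isolated)
24 | lithium salt of 23 | C=C(C(=O)[O-])[C@H]1C/C=C(/CO)CC/C=C(/CO)C[C@H]1O.[Li+] | intermediate
25 | lithium (6R,7R,8R)-6α,8β,14,15-tetrahydroxy-cis,cis-germacra-1(10),4,11(13)-trien-12-oate | C=C(C(=O)[O-])[C@H]1[C@H](O)/C=C(/CO)CC/C=C(/CO)C[C@H]1O.[Li+] | intermediate (not isolated)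
26 | (6R,7R,8R)-8β,14,15-trihydroxy-cis,cis-germacra-1(10),4,11(13)-trien-12,6α-olide | C=C1C(=O)O[C@@H]2/C=C(/CO)CC/C=C(/CO)C[C@@H](O)[C@@H]12 | intermediate
27 | 14,15-bis-O-(tert-butyldimethylsilyl) ether of 26 | C=C1C(=O)O[C@@H]2/C=C(/CO[Si](C)(C)C(C)(C)C)CC/C=C(/CO[Si](C)(C)C(C)(C)C)C[C@@H](O)[C@@H]12 | intermediate
28 | angelic acid, (2Z)-2-methylbut-2-enoic acid | C/C=C(/C)C(=O)O | starting material
29 | angelic 2,4,6-trichlorobenzoic anhydride | C/C=C(/C)C(=O)OC(=O)c1c(Cl)cc(Cl)cc1Cl | intermediate (not isolated)
30 | 14,15-bis-O-(tert-butyldimethylsilyl) ether of the target | C=C1C(=O)O[C@@H]2/C=C(/CO[Si](C)(C)C(C)(C)C)CC/C=C(/CO[Si](C)(C)C(C)(C)C)C[C@@H](OC(=O)/C(C)=C\C)[C@@H]12 | intermediate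
31 | (6R,7R,8R)-8β-angeloyloxy-14,15-dihydroxy-cis,cis-germacra-1(10),4,11(13)-trien-12,6α-olide (CNP0182172.4) | C=C1C(=O)O[C@@H]2/C=C(/CO)CC/C=C(/CO)C[C@@H](OC(=O)/C(C)=C\C)[C@@H]12 | target

## Step count and least certain steps

Total: 17 steps. Longest linear sequence: 13 steps (steps 1, 2, 4, 5, 9, 10, 11, 12, 13, 14, 15, 16, 17). Step 3 and steps 6–8 are side branches.

**Step 14 (key step; the one step beyond known chemistry).** The most likely failure is that no enzyme variant turns the substrate over, or that oxidation goes to the wrong site: hydroxylation at C2, C3 or C9, oxidation of the C14 or C15 carbinols, or epoxidation. The pocket of this enzyme class evolved for trans,trans substrates without hydroxymethyl groups, so the cis,cis ring may not place C6 over the iron. A second failure is lactonisation onto C8 if the pH drifts down before oxidation.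

The fallback uses known reactions and puts the C6 oxygen in before the ring is closed. It sets out from aldehyde 20. D-Proline-catalysed α-aminoxylation with nitrosobenzene in DMSO should give the (6S)-α-anilinooxy aldehyde F1. L-Proline is known to give the R series with simple aldehydes, and the C6 centre needed here is S in the priority order of the aldehyde. F1 is cyclised at once under the conditions of step 11 to the macrocyclic γ-anilinooxy enoate F2. Zn in acetic acid cleaves the N–O bond to the 6α-hydroxy macrocycle F3. iBu2AlH as in step 12 gives the lactol tetraol F4. Chlorite oxidation as in step 13, without the hydroxide finish and followed by brief treatment with pyridinium p-toluenesulfonate, should lactonise the resulting dihydroxy acid onto C6. The route is rejoined at 26. The weak point of this fallback is the choice between the trans-fused 12,6-lactone and the cis-fused 12,8-lactone; the former is expected to be the more stable, as in the natural 8β-hydroxy germacranolides.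

**Step 11 (ring closure).** The most likely failure is oligomerisation or cyclodimerisation in place of ring closure, because a ten-membered ring is entropically and enthalpically costly even with the lactone template. A slower side path is conjugate addition of the phosphonate anion to the methylene lactone.

The fallback closes the same bond by metathesis. It sets out from alcohol 19. Paraformaldehyde and K2CO3 in THF convert the phosphonoacetate into the 2-substituted acrylate alcohol F5 (olefination with formaldehyde). Dess–Martin oxidation gives the acrylate aldehyde F6. Methylenation with Zn, CH2I2 and TiCl4 gives the terminal alkene F7. Ring-closing metathesis with the second-generation Hoveyda–Grubbs catalyst in toluene at 80 °C and high dilution joins the vinyl group to the acrylate and should return 21. The known risk of this variant is attack of the carbene on the C1=C10 alkene with loss of the chain; it is tempered here because that alkene is trisubstituted and conjugated to a tert-butyl ester.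

**Step 9 (allylboration).** The most likely failures are a slow catalysed addition, because the ester group deactivates the allylboronate, and incomplete facial control at C8. A third is migration of the C1=C10 alkene of 11 into conjugation with the aldehyde under acid.

The fallback gives up catalytic induction. It sets out from 11 and 16. Uncatalysed addition in toluene at 80 °C passes through the same chair transition state and should still give the syn adduct, now racemic. Acid in methanol as before gives racemic 19, which is resolved by preparative chromatography on a chiral stationary phase. The unwanted enantiomer F8 is discarded and the route is rejoined at 19.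

**Step 12 (reduction).** The most likely failure is over-reduction of the lactol to the C12 alcohol while the slower tert-butyl ester is being driven to completion, or incomplete reduction of that ester if the temperature is kept low.

The fallback changes the order of events. It sets out from 21. One equivalent of LiOH in THF/H2O at 0 °C opens the lactone much faster than it hydrolyses the two hindered conjugated esters and gives the lithium hydroxy carboxylate diester F9. After drying, iBu2AlH in THF (−78 → 0 °C) reduces both esters while the carboxylate is inert, and a basic work-up gives 24 directly.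

**Step 16 (angeloylation).** The most likely failure is isomerisation of the angeloyl group to the tigloyl group during activation, or slow acylation of the hindered C8 hydroxyl.

The fallback builds the (Z)-alkene on the ester. It sets out from 27. Carbodiimide esterification (DCC, DMAP) with 2-[bis(2,2,2-trifluoroethoxy)phosphoryl]propanoic acid gives the phosphonopropanoate F10. Still–Gennari olefination with acetaldehyde (KN(SiMe3)2, 18-crown-6, THF, −78 °C) is Z-selective and should give 30. The base is used at low temperature and in slight deficit to spare the methylene lactone.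

## Further compounds

F1 | step 14 | (6S,7R,8R)-cis-12,8-lactone aldehyde bearing an anilinooxy group on C6 | C=C1C(=O)O[C@H](C/C(C(=O)OC(C)(C)C)=C\CCC(C(=O)OCC)P(=O)(OCC)OCC)[C@@H]1[C@H](ONc2ccccc2)C=O
F2 | step 14 | 14-tert-butyl 15-ethyl (6R,7R,8R)-6α-(anilinooxy)-cis,cis-germacra-1(10),4,11(13)-trien-12,8β-olide-14,15-dioate | C=C1C(=O)O[C@@H]2C/C(C(=O)OC(C)(C)C)=C\CC/C(C(=O)OCC)=C\[C@@H](ONc3ccccc3)[C@H]12
F3 | step 14 | 14-tert-butyl 15-ethyl (6R,7S,8R)-6α-hydroxy-cis,cis-germacra-1(10),4,11(13)-trien-12,8β-olide-14,15-dioate | C=C1C(=O)O[C@@H]2C/C(C(=O)OC(C)(C)C)=C\CC/C(C(=O)OCC)=C\[C@@H](O)[C@H]12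
F4 | step 14 | (6R,7S,8R)-6α,14,15-trihydroxy-cis,cis-germacra-1(10),4,11(13)-trien-12,8β-lactol (C12 epimers) | C=C1C(O)O[C@@H]2C/C(CO)=C\CC/C(CO)=C\[C@@H](O)[C@H]12
F5 | step 11 | (7R,8R)-cis-12,8-lactone primary alcohol in which C4 is a 2-substituted ethyl acrylate (C4=CH2) | C=C1C(=O)O[C@H](C/C(C(=O)OC(C)(C)C)=C\CCC(=C)C(=O)OCC)[C@@H]1CCO
F6 | step 11 | C5 aldehyde of F5 | C=C1C(=O)O[C@H](C/C(C(=O)OC(C)(C)C)=C\CCC(=C)C(=O)OCC)[C@@H]1CC=O
F7 | step 11 | metathesis substrate: F6 with the aldehyde converted into a terminal alkene (allyl group on C7) | C=C1C(=O)O[C@H](C/C(C(=O)OC(C)(C)C)=C\CCC(=C)C(=O)OCC)[C@@H]1CC=C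
F8 | step 9 | (7S,8S) enantiomer of 19 | C=C1C(=O)O[C@@H](C/C(C(=O)OC(C)(C)C)=C\CCC(C(=O)OCC)P(=O)(OCC)OCC)[C@H]1CCO
F9 | step 12 | lithium (7R,8R)-14-tert-butoxy-15-ethoxy-8β-hydroxy-14,15-dioxo-cis,cis-germacra-1(10),4,11(13)-trien-12-oate | C=C(C(=O)[O-])[C@H]1C/C=C(/C(=O)OCC)CC/C=C(/C(=O)OC(C)(C)C)C[C@H]1O.[Li+]
F10 | step 16 | 8-O-{2-[bis(2,2,2-trifluoroethoxy)phosphoryl]propanoyl} derivative of 27 | C=C1C(=O)O[C@@H]2/C=C(/CO[Si](C)(C)C(C)(C)C)CC/C=C(/CO[Si](C)(C)C(C)(C)C)C[C@@H](OC(=O)C(C)P(=O)(OCC(F)(F)F)OCC(F)(F)F)[C@@H]12
A1 | alternative 1 | ten-membered (E)-enoate (C15 methyl ester) with a phenylsulfonyl group on C2, 4-methoxybenzyl ethers on the C6 and C12 oxygens, a triethylsilyl ether on C8 and a tert-butyldimethylsilyl ether on C14, both ring alkenes cis in the ring | COC(=O)/C1=C/[C@@H](OCc2ccc(OC)cc2)[C@H](C(=C)COCc2ccc(OC)cc2)[C@H](O[Si](CC)(CC)CC)C/C(CO[Si](C)(C)C(C)(C)C)=C\C(S(=O)(=O)c2ccccc2)C1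
A2 | alternative 2 | 8β-hydroxy-14,15-bis(tert-butyldimethylsilyloxy)-cis,cis-germacra-1(10),4-dien-12,6α-olide (C11 still a methylene) | C1C(=O)O[C@@H]2/C=C(/CO[Si](C)(C)C(C)(C)C)CC/C=C(/CO[Si](C)(C)C(C)(C)C)C[C@@H](O)[C@@H]12
A3 | alternative 3 | (8R)-8-(4-methoxybenzyloxy)-14,15-bis(tert-butyldimethylsilyloxy)cyclodeca-1(10),4-dien-6-one, both ring alkenes cis in the ring | O=C1C[C@H](OCc2ccc(OC)cc2)C/C(CO[Si](C)(C)C(C)(C)C)=C\CC/C(CO[Si](C)(C)C(C)(C)C)=C\1
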